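**Plan**
- Retrosynthesis: the C3–OH is removed first (C3–H hydroxylation). Ring C is then cut at O1–C2 and C2–C3, giving a diprenylated phloroacetophenone (ring A) and 2,2-dimethylchromene-7-carboxylic acid (rings B and D).
- Rings B and D are cut together at C3'–C4' and C5'–C6'. This traces ring B back to a pyridazine plus a terminal alkyne, with loss of N2.
- Enabling feature: ring D supplies a four-atom strap across the C3'–C4' bond, made of the ether oxygen on C3', the CMe2 carbon and the cis CH=CH that ends on C4'. Used as a tether from the oxygen-bearing pyridazine carbon to the alkyne, it enforces the otherwise mismatched meta relation of C3'–O to C1'.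
- Forward order: Z-enynol chain, ether link to the pyridazine, rings B and D in one step. Ring A is bought and diprenylated, ring C is closed last, then the 3-OH is installed and the protecting groups removed.
- Stereochemistry: the target has no stereocentre. The only element is the Z alkene, set by anti hydroiodination of methyl propiolate and carried into ring D.

Key step: step 6

Remark: a metal salt that differs from a numbered compound only by exchange of an O–H proton (alkoxide, phenolate, enolate, carboxylate) is counted as that compound and gets no number. The 1,3-diketone is drawn as its diketo tautomer.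

**Step 1**
Reactants: 1 methyl propiolate
Product: 2 methyl (Z)-3-iodoacrylate
Conditions: NaI, AcOH, 70 °C
Reagents that add atoms: sodium iodide [Na+].[I-]
Why: Conjugate hydroiodination of an ynoate, in which iodide and the proton from acetic acid add anti, should give the kinetic Z-β-iodoacrylate as long as the temperature stays moderate.

**Step 2**
Reactants: 2 methyl (Z)-3-iodoacrylate
Product: 4 (Z)-4-iodo-2-methylbut-3-en-2-ol, via (Z)-4-iodobut-3-en-2-one 3 (not isolated)
Conditions: MeMgBr (2.5 equiv), Et2O, −78 to 0 °C
Reagents that add atoms: methylmagnesium bromide C[Mg]Br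
Why: Double Grignard 1,2-addition to the ester should be faster at low temperature than attack at the β-carbon or iodine–magnesium exchange, and it does not touch the alkene geometry.

**Step 3**
Reactants: 4 (Z)-4-iodo-2-methylbut-3-en-2-ol; 5 trimethylsilylacetylene
Product: 6 (Z)-2-methyl-6-(trimethylsilyl)hex-3-en-5-yn-2-ol
Conditions: PdCl2(PPh3)2 (cat.), CuI (cat.), Et3N, THF, rt
Reagents that add atoms: none
Why: Sonogashira coupling of a Z-alkenyl iodide runs at room temperature with retention of geometry and tolerates the free tertiary alcohol.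

**Step 4**
Reactants: 6 (Z)-2-methyl-6-(trimethylsilyl)hex-3-en-5-yn-2-ol
Product: 7 (Z)-2-methylhex-3-en-5-yn-2-ol
Conditions: K2CO3 (cat.), MeOH, 0 °C to rt
Reagents that add atoms: none
Why: Carbonate-catalysed methanolysis of the alkynyl C–Si bond (protodesilylation) is mild enough to leave the Z alkene and the alcohol unchanged.

**Step 5**
Reactants: 7 (Z)-2-methylhex-3-en-5-yn-2-ol; 8 methyl 6-chloropyridazine-4-carboxylate
Product: 9 methyl 6-{[(3Z)-2-methylhex-3-en-5-yn-2-yl]oxy}pyridazine-4-carboxylate
Conditions: NaH, THF, 0 °C; then 8, 0 °C to rt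
Reagents that add atoms: none
Why: Nucleophilic aromatic substitution (addition–elimination) at a chlorine-bearing carbon next to ring nitrogen is known for tertiary alkoxides on chloropyridazines, and the pre-formed sodium alkoxide at 0 °C should attack the methyl ester or close 5-exo onto its own alkyne only slowly.

**Step 6**
Reactants: 9 methyl 6-{[(3Z)-2-methylhex-3-en-5-yn-2-yl]oxy}pyridazine-4-carboxylate
Product: 11 methyl 2,2-dimethyl-2H-chromene-7-carboxylate, via bridged diazabicyclooctatriene adduct 10 (not isolated)
Conditions: PhNEt2 (high dilution), BHT (cat.), 180 °C, sealed tube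
Reagents that add atoms: none
Why: The C4 ester makes the diazine a better 4π acceptor, so the tethered terminal alkyne should add across C6 and C3 in an intramolecular inverse-electron-demand [4+2] cycloaddition (inner alkyne carbon to the oxygen-bearing C6, terminal carbon to C3), after which adduct 10 expels dinitrogen by retro-[4+2] and aromatises irreversibly. The closest known reaction type is the thermal intramolecular Diels–Alder/nitrogen extrusion of 3-(alkynyloxy)- and 3-(alkynylamino)pyridazines to dihydrobenzofurans, chromans and indolines, and the unsaturated tether is a new substrate within that class. Ring D closes in the fused mode as the six-membered ring C6–O–CMe2–CH=CH–C(inner alkyne) at the moment of cycloaddition, and ring B is assembled from pyridazine C3 to C6 plus both alkyne carbons once nitrogen has left. No stereocentre remains, because the two bridgeheads of racemic 10 become sp2 carbons, and the Z alkene passes unchanged into the ring D double bond. The selectivity required is regiochemical (oxygen meta and alkenyl carbon para to the ester-bearing carbon), and the tether length and Z geometry secure it, because the reverse orientation would need a strained bridged ring and the tether alkene sits too close to C6 to act as dienophile. The gem-dimethyl group and the rigid cis alkene lower the entropic cost, while the basic solvent and BHT are meant to suppress acid-triggered ionisation of the tertiary allylic ether and radical Z/E isomerisation.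

**Step 7**
Reactants: 11 methyl 2,2-dimethyl-2H-chromene-7-carboxylate
Product: 12 2,2-dimethyl-2H-chromene-7-carboxylic acid
Conditions: LiOH, THF/MeOH/H2O, rt; then 1 M HCl
Reagents that add atoms: lithium hydroxide [Li+].[OH-]
Why: Saponification of an unhindered methyl benzoate is routine, and the chromene ether and alkene are inert to aqueous hydroxide and to brief dilute acid.

**Step 8**
Reactants: 13 2,4,6-trihydroxyacetophenone; 14 prenyl bromide (2.1 equiv)
Product: 16 1-[2,4,6-trihydroxy-3,5-bis(3-methylbut-2-en-1-yl)phenyl]ethan-1-one, via monoprenyl ketone 15 (not isolated)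
Conditions: KOH, H2O, 0 °C to rt
Reagents that add atoms: none
Why: C-prenylation of the ambident acylphloroglucinol phenolate in water, where solvation of oxygen steers the soft allylic bromide to carbon, is the known entry to 3,5-diprenyl acylphloroglucinols and should fill the two free ring positions in turn.

**Step 9**
Reactants: 16 1-[2,4,6-trihydroxy-3,5-bis(3-methylbut-2-en-1-yl)phenyl]ethan-1-one
Product: 17 1-[2-hydroxy-4,6-bis(methoxymethoxy)-3,5-bis(3-methylbut-2-en-1-yl)phenyl]ethan-1-one
Conditions: MOMCl (2.2 equiv), i-Pr2NEt, CH2Cl2, 0 °C to rt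
Reagents that add atoms: chloromethyl methyl ether COCCl
Why: In this selective O-alkylation (MOM acetal protection) the hard electrophile reacts at oxygen, and the last hydroxyl should stay free because its hydrogen bond to the acetyl carbonyl lowers its reactivity.

**Step 10**
Reactants: 17 1-[2-hydroxy-4,6-bis(methoxymethoxy)-3,5-bis(3-methylbut-2-en-1-yl)phenyl]ethan-1-one; 12 2,2-dimethyl-2H-chromene-7-carboxylic acid
Product: 18 2-acetyl-3,5-bis(methoxymethoxy)-4,6-bis(3-methylbut-2-en-1-yl)phenyl 2,2-dimethyl-2H-chromene-7-carboxylate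
Conditions: EDC·HCl, DMAP, CH2Cl2, rt
Reagents that add atoms: none
Why: Steglich-type esterification through the acylpyridinium ion acylates hindered, chelated phenols under neutral conditions that spare the MOM acetals, prenyl groups and chromene.

**Step 11**
Reactants: 18 2-acetyl-3,5-bis(methoxymethoxy)-4,6-bis(3-methylbut-2-en-1-yl)phenyl 2,2-dimethyl-2H-chromene-7-carboxylate
Product: 20 2-(2,2-dimethyl-2H-chromen-7-yl)-5,7-bis(methoxymethoxy)-6,8-bis(3-methylbut-2-en-1-yl)-4H-chromen-4-one, via 1,3-diketone 19 (not isolated)
Conditions: DBU, pyridine, 90 °C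
Reagents that add atoms: none
Why: In the known DBU/pyridine one-pot flavone variant of the Baker–Venkataraman rearrangement, the acetyl enolate takes over the neighbouring aroyl group (C2–C3 bond) and the freed phenol then adds to the aroyl carbonyl and loses water (O1–C2 bond), so ring C should close without any acid reaching the MOM acetals.

**Step 12**
Reactants: 20 2-(2,2-dimethyl-2H-chromen-7-yl)-5,7-bis(methoxymethoxy)-6,8-bis(3-methylbut-2-en-1-yl)-4H-chromen-4-one
Product: 23 2-(2,2-dimethyl-2H-chromen-7-yl)-3-hydroxy-5,7-bis(methoxymethoxy)-6,8-bis(3-methylbut-2-en-1-yl)-4H-chromen-4-one, via 3-lithioflavone 21 (not isolated), via lithium flavon-3-yl(trimethoxy)borate 22 (not isolated)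
Conditions: LDA, THF, −78 °C; B(OMe)3, −78 to 0 °C; AcOH, 30% H2O2, 0 °C
Reagents that add atoms: hydrogen peroxide OO; in the intermediates only: lithium diisopropylamide [Li+].CC(C)[N-]C(C)C (lithium of 21 and 22) and trimethyl borate COB(OC)OC (boron and methoxy groups of 22)
Why: Lithiation–borylation–oxidation at C3–H, the kinetically most acidic C–H of a fully protected flavone, is a known flavone-to-flavonol conversion, and the C–B oxidation with cold peroxide should leave the prenyl and chromene alkenes alone, unlike dioxirane or peracid methods.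

**Step 13**
Reactants: 23 2-(2,2-dimethyl-2H-chromen-7-yl)-3-hydroxy-5,7-bis(methoxymethoxy)-6,8-bis(3-methylbut-2-en-1-yl)-4H-chromen-4-one
Product: 24 target
Conditions: 3 M aq. HCl, MeOH, 50 °C
Reagents that add atoms: none
Why: Acid-catalysed transacetalisation of aryl MOM ethers to methanol is the standard last step for prenylated flavonoids, and under short, mild exposure it should be faster than addition of the freed phenols to the prenyl groups.

**Compound list**
1 | methyl propiolate | C#CC(=O)OC | starting material
2 | methyl (Z)-3-iodoacrylate | COC(=O)/C=C\I | intermediate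
3 | (Z)-4-iodobut-3-en-2-one (not isolated) | CC(=O)/C=C\I | intermediate
4 | (Z)-4-iodo-2-methylbut-3-en-2-ol | CC(C)(O)/C=C\I | intermediate
5 | trimethylsilylacetylene | C#C[Si](C)(C)C | starting material
6 | (Z)-2-methyl-6-(trimethylsilyl)hex-3-en-5-yn-2-ol | CC(C)(O)/C=C\C#C[Si](C)(C)C | intermediate
7 | (Z)-2-methylhex-3-en-5-yn-2-ol | CC(C)(O)/C=C\C#C | intermediate
8 | methyl 6-chloropyridazine-4-carboxylate | COC(=O)c1cnnc(Cl)c1 | starting material
9 | methyl 6-{[(3Z)-2-methylhex-3-en-5-yn-2-yl]oxy}pyridazine-4-carboxylate | COC(=O)c1cnnc(OC(C)(C)/C=C\C#C)c1 | intermediate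
10 | 2,3-diazabicyclo[2.2.2]octa-2,5,7-triene adduct, racemic, one enantiomer drawn; bridgeheads are former pyridazine C6 and C3, the 2H-pyran ring is fused through C6 and the inner alkyne carbon (not isolated) | O1C(C)(C)C=CC2=C[C@H]3N=N[C@@]12C=C3C(=O)OC | intermediate
11 | methyl 2,2-dimethyl-2H-chromene-7-carboxylate | COC(=O)c1ccc2c(c1)OC(C)(C)C=C2 | intermediate
12 | 2,2-dimethyl-2H-chromene-7-carboxylic acid | OC(=O)c1ccc2c(c1)OC(C)(C)C=C2 | intermediate
13 | 2,4,6-trihydroxyacetophenone | CC(=O)c1c(O)cc(O)cc1O | starting material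
14 | prenyl bromide (1-bromo-3-methylbut-2-ene) | CC(C)=CCBr | starting material
15 | 1-[2,4,6-trihydroxy-3-(3-methylbut-2-en-1-yl)phenyl]ethan-1-one (not isolated) | CC(=O)c1c(O)cc(O)c(CC=C(C)C)c1O | intermediate
16 | 1-[2,4,6-trihydroxy-3,5-bis(3-methylbut-2-en-1-yl)phenyl]ethan-1-one | CC(=O)c1c(O)c(CC=C(C)C)c(O)c(CC=C(C)C)c1O | intermediate
17 | 1-[2-hydroxy-4,6-bis(methoxymethoxy)-3,5-bis(3-methylbut-2-en-1-yl)phenyl]ethan-1-one | CC(=O)c1c(O)c(CC=C(C)C)c(OCOC)c(CC=C(C)C)c1OCOC | intermediate
18 | 2-acetyl-3,5-bis(methoxymethoxy)-4,6-bis(3-methylbut-2-en-1-yl)phenyl 2,2-dimethyl-2H-chromene-7-carboxylate | CC(=O)c1c(OC(=O)c2ccc3c(c2)OC(C)(C)C=C3)c(CC=C(C)C)c(OCOC)c(CC=C(C)C)c1OCOC | intermediate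
19 | 1-(2,2-dimethyl-2H-chromen-7-yl)-3-[2-hydroxy-4,6-bis(methoxymethoxy)-3,5-bis(3-methylbut-2-en-1-yl)phenyl]propane-1,3-dione (not isolated) | O=C(CC(=O)c1ccc2c(c1)OC(C)(C)C=C2)c1c(O)c(CC=C(C)C)c(OCOC)c(CC=C(C)C)c1OCOC | intermediate
20 | 2-(2,2-dimethyl-2H-chromen-7-yl)-5,7-bis(methoxymethoxy)-6,8-bis(3-methylbut-2-en-1-yl)-4H-chromen-4-one | COCOc1c(CC=C(C)C)c(OCOC)c2c(=O)cc(-c3ccc4c(c3)OC(C)(C)C=C4)oc2c1CC=C(C)C | intermediate
21 | 3-lithio derivative of 20 (not isolated) | COCOc1c(CC=C(C)C)c(OCOC)c2c(=O)c([Li])c(-c3ccc4c(c3)OC(C)(C)C=C4)oc2c1CC=C(C)C | intermediate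
22 | lithium trimethoxyborate at C3 of 20 (not isolated) | [Li+].COCOc1c(CC=C(C)C)c(OCOC)c2c(=O)c([B-](OC)(OC)OC)c(-c3ccc4c(c3)OC(C)(C)C=C4)oc2c1CC=C(C)C | intermediate
23 | 2-(2,2-dimethyl-2H-chromen-7-yl)-3-hydroxy-5,7-bis(methoxymethoxy)-6,8-bis(3-methylbut-2-en-1-yl)-4H-chromen-4-one | COCOc1c(CC=C(C)C)c(OCOC)c2c(=O)c(O)c(-c3ccc4c(c3)OC(C)(C)C=C4)oc2c1CC=C(C)C | intermediate
24 | 2-(2,2-dimethyl-2H-chromen-7-yl)-3,5,7-trihydroxy-6,8-bis(3-methylbut-2-en-1-yl)-4H-chromen-4-one | CC(C)=CCc1c(O)c(CC=C(C)C)c2oc(-c3ccc4c(c3)OC(C)(C)C=C4)c(O)c(=O)c2c1O | target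

**Step count**
Total step count: 13.
Longest linear sequence: 11 steps (steps 1 to 7, then 10 to 13, from methyl propiolate). Steps 8 and 9 form the short ring A branch.

**Steps most likely to fail**

1. Step 6 (key step).
   - Risk: at the temperature needed, the cycloaddition may be outrun by loss of the tertiary allylic ether (ionisation, or six-centre elimination towards the pyridazinone) or by an oxygen-to-nitrogen [3,3] allyl shift.
   - Fallback: ring B is bought and only ring D is closed. The fallback sets out from 4. Suzuki–Miyaura coupling of 4 with commercial methyl 3-hydroxy-4-(4,4,5,5-tetramethyl-1,3,2-dioxaborolan-2-yl)benzoate (Pd(PPh3)4, K2CO3, dioxane/H2O, 60 °C) should give, with retention of the Z geometry, methyl 3-hydroxy-4-[(Z)-3-hydroxy-3-methylbut-1-enyl]benzoate F1. Warming F1 with catalytic PPTS in toluene should close the pyran by cyclodehydration, as is known for the Z-diols obtained from coumarins and methyl Grignard reagents. The route is rejoined at 11.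

2. Step 5.
   - Risk: the hindered tertiary alkoxide may substitute too slowly, so that closure of the oxygen onto its own alkyne or acyl attack at the methyl ester takes over.
   - Fallback: the ether bond is made before any alkyne is present, so the substitution can be given more time and warmth. The fallback sets out from 4 and 8. The sodium alkoxide of 4 (NaH, THF, 0 °C to rt) displaces chloride from 8 to give methyl 6-{[(3Z)-4-iodo-2-methylbut-3-en-2-yl]oxy}pyridazine-4-carboxylate F2. Sonogashira coupling with 5 (PdCl2(PPh3)2, CuI, Et3N, THF, rt) gives methyl 6-{[(3Z)-2-methyl-6-(trimethylsilyl)hex-3-en-5-yn-2-yl]oxy}pyridazine-4-carboxylate F3. Protodesilylation (K2CO3, MeOH, 0 °C, degenerate for the methyl ester) rejoins the route at 9.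

3. Step 12.
   - Risk: deprotonation may be incomplete or may stray to the benzylic/allylic CH2 groups, the 3-lithio species may ring-open before it is trapped, and the oxidative work-up may begin to epoxidise the prenyl groups.
   - Fallback: ring C and the 3-OH are made together from a chalcone, so steps 7 and 10 to 12 are bypassed. The fallback sets out from 11 and 17. Reduction of 11 with i-Bu2AlH (CH2Cl2, −78 °C) gives (2,2-dimethyl-2H-chromen-7-yl)methanol F4. MnO2 (CH2Cl2, rt) gives 2,2-dimethyl-2H-chromene-7-carbaldehyde F5. Claisen–Schmidt condensation with 17 (KOH, EtOH, rt) gives (E)-3-(2,2-dimethyl-2H-chromen-7-yl)-1-[2-hydroxy-4,6-bis(methoxymethoxy)-3,5-bis(3-methylbut-2-en-1-yl)phenyl]prop-2-en-1-one F6. Algar–Flynn–Oyamada oxidative cyclisation (30% H2O2, NaOH, MeOH, 0 °C), in which the nucleophilic peroxide attacks only the enone, rejoins the route at 23.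

**Further compounds**
F1 | step 6 | methyl 3-hydroxy-4-[(Z)-3-hydroxy-3-methylbut-1-enyl]benzoate | COC(=O)c1ccc(/C=C\C(C)(C)O)c(O)c1
F2 | step 5 | methyl 6-{[(3Z)-4-iodo-2-methylbut-3-en-2-yl]oxy}pyridazine-4-carboxylate | COC(=O)c1cnnc(OC(C)(C)/C=C\I)c1
F3 | step 5 | methyl 6-{[(3Z)-2-methyl-6-(trimethylsilyl)hex-3-en-5-yn-2-yl]oxy}pyridazine-4-carboxylate | COC(=O)c1cnnc(OC(C)(C)/C=C\C#C[Si](C)(C)C)c1
F4 | step 12 | (2,2-dimethyl-2H-chromen-7-yl)methanol | OCc1ccc2c(c1)OC(C)(C)C=C2
F5 | step 12 | 2,2-dimethyl-2H-chromene-7-carbaldehyde | O=Cc1ccc2c(c1)OC(C)(C)C=C2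
F6 | step 12 | (E)-3-(2,2-dimethyl-2H-chromen-7-yl)-1-[2-hydroxy-4,6-bis(methoxymethoxy)-3,5-bis(3-methylbut-2-en-1-yl)phenyl]prop-2-en-1-one | O=C(/C=C/c1ccc2c(c1)OC(C)(C)C=C2)c1c(O)c(CC=C(C)C)c(OCOC)c(CC=C(C)C)c1OCOC
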